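**Strategy.** The route rests on a [3+3] union of a ring A phenol, used as a C,O-dinucleophile, with a three-carbon bis-electrophile that already carries ring B and the C3 methoxy stereocentre. In one flask the ortho-lithiated phenoxide acylates a Weinreb amide (C4–C4a), and the acid quench ionises the benzylic carbinol so that the phenolic oxygen closes the pyranone ring (O1–C2) trans to the C3 methoxy group. The step exploits the para-methoxy and ortho-alkoxy groups of ring B, which make C2 an easily formed cation, and the mirror-symmetric ring A phenol, which offers a single acylation site. The precursors are a bromophenol and an Evans syn-aldol-derived β-hydroxy-α-methoxy Weinreb amide.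

Key step: step 7

Remark: the 2,3-trans relationship of the target corresponds to (2R,3R); ring closure at C2 is taken to be stereoconvergent, so only the C3 configuration has to be carried through the route.

**Step 1**
Reactants: 1 4-(benzyloxy)-3,5-dimethoxybenzaldehyde
Product: 3 4-(benzyloxy)-3,5-dimethoxyphenol, via aryl formate 2 (not isolated)
Conditions: mCPBA, CH2Cl2, 0 °C → rt; then K2CO3 (cat.), MeOH, rt
Reagents that add atoms: mCPBA, OOC(=O)c1cccc(Cl)c1
Why: Baeyer–Villiger (Dakin-type) oxidation in which the electron-rich aryl group migrates in preference to hydride, followed by methanolysis of the formate to free the phenol.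

**Step 2**
Reactants: 3 4-(benzyloxy)-3,5-dimethoxyphenol
Product: 4 4-(benzyloxy)-2-bromo-3,5-dimethoxyphenol
Conditions: NBS (1.0 equiv), CH2Cl2, −78 → 0 °C
Reagents that add atoms: N-bromosuccinimide, O=C1CCC(=O)N1Br
Why: Electrophilic aromatic bromination ortho to the hydroxyl group, where the two open positions are equivalent by symmetry so that only one monobromide can form.

**Step 3**
Reactants: 5 2,3-dihydroxy-4-methoxybenzaldehyde
Product: 6 2,3-bis(benzyloxy)-4-methoxybenzaldehyde
Conditions: BnBr (2.4 equiv), K2CO3, DMF, 60 °C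
Reagents that add atoms: benzyl bromide, BrCc1ccccc1
Why: Williamson ether synthesis on both phenolic hydroxyls, which should go to completion with excess base and halide.

**Step 4**
Reactants: 7 (R)-4-benzyloxazolidin-2-one; 8 methoxyacetyl chloride
Product: 9 (R)-4-benzyl-3-(methoxyacetyl)oxazolidin-2-one
Conditions: n-BuLi, THF, −78 °C; then 8, −78 → 0 °C
Reagents that add atoms: none
Why: N-acylation of the lithiated oxazolidinone with the acid chloride, the standard way to load an Evans auxiliary.

**Step 5**
Reactants: 9 (R)-4-benzyl-3-(methoxyacetyl)oxazolidin-2-one; 6 2,3-bis(benzyloxy)-4-methoxybenzaldehyde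
Product: 11 (4R)-4-benzyl-3-[(2R,3S)-3-[2,3-bis(benzyloxy)-4-methoxyphenyl]-3-hydroxy-2-methoxypropanoyl]oxazolidin-2-one, via Z-boron enolate 10 (not isolated)
Conditions: Bu2BOTf, Et3N, CH2Cl2, −78 → 0 °C; then 6, −78 → 0 °C; then pH 7 buffer (NaH2PO4/Na2HPO4), MeOH, 30% H2O2, 0 °C
Reagents that add atoms: none
Why: Evans syn-aldol in which the Z-boron enolate reacts through a closed chair (Zimmerman–Traxler) transition state on the enolate face remote from the benzyl group of the (R)-auxiliary, which should set the (2R) methoxy centre that becomes C3 of the target together with the (3S) carbinol.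

**Step 6**
Reactants: 11 (4R)-4-benzyl-3-[(2R,3S)-3-[2,3-bis(benzyloxy)-4-methoxyphenyl]-3-hydroxy-2-methoxypropanoyl]oxazolidin-2-one
Product: 12 (2R,3S)-3-[2,3-bis(benzyloxy)-4-methoxyphenyl]-3-hydroxy-N,2-dimethoxy-N-methylpropanamide
Conditions: MeNH(OMe)·HCl, AlMe3, CH2Cl2, −20 → 0 °C; then aq. potassium sodium tartrate (KNaC4H4O6)
Reagents that add atoms: N,O-dimethylhydroxylamine hydrochloride, CNOC.Cl
Why: Aluminium-amide transamination (Weinreb amide formation) at the exocyclic imide carbonyl, assisted by the free β-hydroxyl, should release the auxiliary without touching either stereocentre.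

**Step 7**
Reactants: 4 4-(benzyloxy)-2-bromo-3,5-dimethoxyphenol; 12 (2R,3S)-3-[2,3-bis(benzyloxy)-4-methoxyphenyl]-3-hydroxy-N,2-dimethoxy-N-methylpropanamide
Product: 15 (2R,3R)-6-(benzyloxy)-2-[2,3-bis(benzyloxy)-4-methoxyphenyl]-3,5,7-trimethoxychroman-4-one, via dilithiated phenol 13 (not isolated), via hydroxy ketone 14 (not isolated)
Conditions: 4 (1.3 equiv), t-BuLi (3.1 equiv per 4), Et2O/THF, −78 °C; add 12 (pre-treated with i-PrMgCl, 1.0 equiv, THF, −40 °C), −78 → −20 °C; then CF3CO2H (excess), CH2Cl2, −78 → 0 °C, same flask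
Reagents that add atoms: none
Why: Bromine–lithium exchange on the lithium phenoxide of 4 gives the C,O-dianion 13, whose aryl carbon attacks the N-methoxy-N-methyl amide of 12 to form the C4–C4a bond and a chelated tetrahedral adduct that resists over-addition and epimerisation; acid then releases ketone 14 and ionises its benzylic carbinol to a cation stabilised by the para-methoxy and ortho-benzyloxy groups of ring B, which the phenolic oxygen ortho to the ketone captures to form the O1–C2 bond. The closest known reaction types are the ketone synthesis from an aryllithium and a Weinreb amide and the acid-mediated cyclodehydration of 2'-hydroxy-β-hydroxydihydrochalcones to flavanones. The pyranone ring closes in a 6-exo-trig mode, the oxygen adding to the trigonal cationic C2 whose π-system lies outside the new ring. C3 is carried over unchanged from 12, and the re-formed C2 centre is controlled by C3: closure through a half-chair with the aryl and methoxy groups both pseudo-equatorial, which is also the thermodynamic arrangement, should give the 2,3-trans (2R,3R) isomer from either carbinol epimer. The step needs C- rather than O-acylation at a single site, secured by the carbon–lithium bond at the only type of ortho position of the symmetric phenol, and ring closure through one oxygen only, secured because the C5 and C6 oxygens are capped as methyl and benzyl ethers. It also needs ring closure to outrun loss of the C3 proton to the α-methoxychalcone, which the intramolecular six-membered capture at low temperature should favour.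

**Step 8**
Reactants: 15 (2R,3R)-6-(benzyloxy)-2-[2,3-bis(benzyloxy)-4-methoxyphenyl]-3,5,7-trimethoxychroman-4-one
Product: 16 (2R,3R)-2-(2,3-dihydroxy-4-methoxyphenyl)-5,6-dihydroxy-3,7-dimethoxychroman-4-one
Conditions: BCl3 (excess), C6HMe5, CH2Cl2, −78 → 0 °C; then MeOH, aq. HCl
Reagents that add atoms: none
Why: Lewis-acid ether cleavage in which BCl3 with pentamethylbenzene as benzyl-cation trap removes the three aryl benzyl ethers and the C5 methyl ether peri to the C4 carbonyl is cleaved through its boron chelate, whereas the C7, C4' and aliphatic C3 methyl ethers lack this activation and neither stereocentre is involved.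

**Compound list**
1 | 4-(benzyloxy)-3,5-dimethoxybenzaldehyde | COc1cc(C=O)cc(OC)c1OCc1ccccc1 | starting material
2 | 4-(benzyloxy)-3,5-dimethoxyphenyl formate | COc1cc(OC=O)cc(OC)c1OCc1ccccc1 | intermediate
3 | 4-(benzyloxy)-3,5-dimethoxyphenol | COc1cc(O)cc(OC)c1OCc1ccccc1 | intermediate
4 | 4-(benzyloxy)-2-bromo-3,5-dimethoxyphenol | COc1cc(O)c(Br)c(OC)c1OCc1ccccc1 | intermediate
5 | 2,3-dihydroxy-4-methoxybenzaldehyde | COc1ccc(C=O)c(O)c1O | starting material
6 | 2,3-bis(benzyloxy)-4-methoxybenzaldehyde | COc1ccc(C=O)c(OCc2ccccc2)c1OCc1ccccc1 | intermediate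
7 | (R)-4-benzyloxazolidin-2-one | O=C1N[C@H](Cc2ccccc2)CO1 | starting material
8 | methoxyacetyl chloride | COCC(Cl)=O | starting material
9 | (R)-4-benzyl-3-(methoxyacetyl)oxazolidin-2-one | COCC(=O)N1[C@H](Cc2ccccc2)COC1=O | intermediate
10 | (R)-4-benzyl-3-[(Z)-1-(dibutylboryloxy)-2-methoxyethenyl]oxazolidin-2-one | CCCCB(CCCC)O/C(=C\OC)N1[C@H](Cc2ccccc2)COC1=O | intermediate
11 | (4R)-4-benzyl-3-[(2R,3S)-3-[2,3-bis(benzyloxy)-4-methoxyphenyl]-3-hydroxy-2-methoxypropanoyl]oxazolidin-2-one | COc1ccc([C@H](O)[C@@H](OC)C(=O)N2[C@H](Cc3ccccc3)COC2=O)c(OCc2ccccc2)c1OCc1ccccc1 | intermediate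
12 | (2R,3S)-3-[2,3-bis(benzyloxy)-4-methoxyphenyl]-3-hydroxy-N,2-dimethoxy-N-methylpropanamide | COc1ccc([C@H](O)[C@@H](OC)C(=O)N(C)OC)c(OCc2ccccc2)c1OCc1ccccc1 | intermediate
13 | lithium 4-(benzyloxy)-2-lithio-3,5-dimethoxyphenoxide | [Li]Oc1cc(OC)c(OCc2ccccc2)c(OC)c1[Li] | intermediate
14 | (2R,3S)-1-[3-(benzyloxy)-6-hydroxy-2,4-dimethoxyphenyl]-3-[2,3-bis(benzyloxy)-4-methoxyphenyl]-3-hydroxy-2-methoxypropan-1-one | COc1ccc([C@H](O)[C@@H](OC)C(=O)c2c(O)cc(OC)c(OCc3ccccc3)c2OC)c(OCc2ccccc2)c1OCc1ccccc1 | intermediate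
15 | (2R,3R)-6-(benzyloxy)-2-[2,3-bis(benzyloxy)-4-methoxyphenyl]-3,5,7-trimethoxychroman-4-one | COc1ccc([C@H]2Oc3cc(OC)c(OCc4ccccc4)c(OC)c3C(=O)[C@@H]2OC)c(OCc2ccccc2)c1OCc1ccccc1 | intermediate
16 | (2R,3R)-2-(2,3-dihydroxy-4-methoxyphenyl)-5,6-dihydroxy-3,7-dimethoxychroman-4-one | COc1ccc([C@H]2Oc3cc(OC)c(O)c(O)c3C(=O)[C@@H]2OC)c(O)c1O | target

**Count.** Total steps: 8. Longest linear sequence: 5 steps (steps 4, 5, 6, 7, 8).

**Steps most likely to fail**

1. Step 7 (key step). The hindered aryllithium may deprotonate the amide alpha position instead of adding. In the acid stage the benzylic cation may lose the C3 proton to give the α-methoxychalcone, which would erode the C3 configuration. The fallback sets out from 4 and 12 and reverses the order of bond formation. A Mitsunobu etherification (PPh3, DIAD, THF, 0 °C) of phenol 4 with the benzylic alcohol of 12 should proceed with inversion to the aryl ether (2R,3R)-3-[4-(benzyloxy)-2-bromo-3,5-dimethoxyphenoxy]-3-[2,3-bis(benzyloxy)-4-methoxyphenyl]-N,2-dimethoxy-N-methylpropanamide F1. Bromine–lithium exchange (t-BuLi, THF, −78 °C) would then give the aryllithium (2R,3R)-3-[4-(benzyloxy)-2-lithio-3,5-dimethoxyphenoxy]-3-[2,3-bis(benzyloxy)-4-methoxyphenyl]-N,2-dimethoxy-N-methylpropanamide F2. This should close onto the Weinreb amide (Parham cyclisation) and, after aqueous NH4Cl, come back to the route at 15. No cation is involved, so C3 cannot be lost by elimination.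

2. Step 8. Over-dealkylation at the C7 or C4' methyl ethers next to the newly freed hydroxyls, or Lewis-acid opening of the C2–O1 bond with epimerisation, may compete. The fallback sets out from 15 and separates the two events with chemoselective reagents. MgI2·OEt2 (toluene/Et2O, rt → 50 °C) should cleave only the chelated C5 methyl ether to give (2R,3R)-6-(benzyloxy)-2-[2,3-bis(benzyloxy)-4-methoxyphenyl]-5-hydroxy-3,7-dimethoxychroman-4-one F3. Hydrogenolysis (H2, 10% Pd/C, EtOAc/MeOH, rt) of the three benzyl ethers then comes back to the route at 16.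

3. Step 2. Over-bromination or oxidative dealkylation of the para-alkoxyphenol to a quinone may consume the phenol. The fallback sets out from 3 and replaces halogen–metal exchange by directed ortho-metalation. MOMCl, i-Pr2NEt, CH2Cl2 should give 2-(benzyloxy)-1,3-dimethoxy-5-(methoxymethoxy)benzene F4. n-BuLi (THF, 0 °C) should lithiate the position between the methoxymethoxy and methoxy groups to give [3-(benzyloxy)-2,4-dimethoxy-6-(methoxymethoxy)phenyl]lithium F5. Addition of 12 (pre-treated with i-PrMgCl) and a quench with HCl in MeOH would release (2R,3S)-1-[3-(benzyloxy)-2,4-dimethoxy-6-(methoxymethoxy)phenyl]-3-[2,3-bis(benzyloxy)-4-methoxyphenyl]-3-hydroxy-2-methoxypropan-1-one F6. F6 loses its methoxymethyl group to 14 under the same acid, and 14 closes as in step 7, coming back to the route at 15.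

**Further compounds**
F1 | step 7 | (2R,3R)-3-[4-(benzyloxy)-2-bromo-3,5-dimethoxyphenoxy]-3-[2,3-bis(benzyloxy)-4-methoxyphenyl]-N,2-dimethoxy-N-methylpropanamide | COc1ccc([C@@H](Oc2cc(OC)c(OCc3ccccc3)c(OC)c2Br)[C@@H](OC)C(=O)N(C)OC)c(OCc2ccccc2)c1OCc1ccccc1
F2 | step 7 | (2R,3R)-3-[4-(benzyloxy)-2-lithio-3,5-dimethoxyphenoxy]-3-[2,3-bis(benzyloxy)-4-methoxyphenyl]-N,2-dimethoxy-N-methylpropanamide | COc1ccc([C@@H](Oc2cc(OC)c(OCc3ccccc3)c(OC)c2[Li])[C@@H](OC)C(=O)N(C)OC)c(OCc2ccccc2)c1OCc1ccccc1
F3 | step 8 | (2R,3R)-6-(benzyloxy)-2-[2,3-bis(benzyloxy)-4-methoxyphenyl]-5-hydroxy-3,7-dimethoxychroman-4-one | COc1ccc([C@H]2Oc3cc(OC)c(OCc4ccccc4)c(O)c3C(=O)[C@@H]2OC)c(OCc2ccccc2)c1OCc1ccccc1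
F4 | step 2 | 2-(benzyloxy)-1,3-dimethoxy-5-(methoxymethoxy)benzene | COCOc1cc(OC)c(OCc2ccccc2)c(OC)c1
F5 | step 2 | [3-(benzyloxy)-2,4-dimethoxy-6-(methoxymethoxy)phenyl]lithium | COCOc1cc(OC)c(OCc2ccccc2)c(OC)c1[Li]
F6 | step 2 | (2R,3S)-1-[3-(benzyloxy)-2,4-dimethoxy-6-(methoxymethoxy)phenyl]-3-[2,3-bis(benzyloxy)-4-methoxyphenyl]-3-hydroxy-2-methoxypropan-1-one | COc1ccc([C@H](O)[C@@H](OC)C(=O)c2c(OCOC)cc(OC)c(OCc3ccccc3)c2OC)c(OCc2ccccc2)c1OCc1ccccc1
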